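**Retrosynthetic overview**
- The strategy rests on the pyranone ring (O1–C2–C3–C4–C4a–C8a): the C4 carbonyl carbon sits between A-ring C4a and the C3=C2 unit, and O1 sits on the neighbouring C8a. C4 can therefore come from CO, C4a/C8a from an o-iodophenol, and C2/C3 with the B ring from a terminal arylalkyne.
- Target ⇐ tri-O-benzyl flavone (hydrogenolysis) ⇐ 3,5-bis(benzyloxy)-2-iodophenol + CO + 1-(benzyloxy)-4-ethynyl-2,3,6-trimethoxybenzene (Pd carbonylative annulation forming C4a–C4, C4–C3 and O1–C2).
- Iodophenol ⇐ 3,5-bis(benzyloxy)phenol by iodination ortho to the free OH.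
- Alkyne ⇐ 1,2,4-trimethoxybenzene by C3 lithiation/hydroxylation, iodination para to the new OH, O-benzylation, Sonogashira coupling with trimethylsilylacetylene and desilylation.
- Ring order: A and B rings are bought as arenes; the pyranone C ring is the only ring formed, in the key step.

Key step: step 7

Assumption: the target is a planar, achiral flavone with no stereocentre, so "single enantiomer" is read as the single constitution given and no stereocontrol is required.

**Route**

Step 1
Reactants: 1 3,5-bis(benzyloxy)phenol
Product: 2 3,5-bis(benzyloxy)-2-iodophenol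
Conditions: I2 (1.0 equiv), NaHCO3, THF–H2O, 0 °C
Reagents that add atoms: iodine, II
Why: Electrophilic aromatic iodination of an activated phenol, in which one equivalent of iodine at 0 °C should substitute one of the two equivalent carbons ortho to OH because the only other free carbon (C4, para to OH) is screened by two flanking benzyloxy groups; any 4-iodo or diiodo by-product is removed by chromatography.

Step 2
Reactants: 3 1,2,4-trimethoxybenzene
Product: 6 2,3,6-trimethoxyphenol, via (2,3,6-trimethoxyphenyl)lithium 4 (not isolated), via dimethyl (2,3,6-trimethoxyphenyl)boronate 5 (not isolated)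
Conditions: n-BuLi, THF, 0 °C to rt; B(OMe)3, −78 °C to rt; then AcOH, 30% aq. H2O2, 0 °C to rt
Reagents that add atoms: hydrogen peroxide, OO (the phenol oxygen of 6); n-butyllithium, [Li]CCCC (Li of intermediate 4 only); trimethyl borate, COB(OC)OC (B(OMe)2 of intermediate 5 only)
Why: Directed ortho-metalation at C3 of 3, the carbon flanked by two cooperating methoxy groups, followed by borylation and oxidative C–B to C–O conversion (aryl 1,2-shift to peroxide oxygen), a standard arene-to-phenol sequence.

Step 3
Reactants: 6 2,3,6-trimethoxyphenol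
Product: 7 4-iodo-2,3,6-trimethoxyphenol
Conditions: I2 (1.0 equiv), NaHCO3, THF–H2O, 0 °C to rt, dark
Reagents that add atoms: iodine, II
Why: Electrophilic iodination through the phenoxide, where both ortho positions carry methoxy groups so that C4 is the only free carbon conjugated with the phenoxide oxygen, whereas C5 is activated only by ether oxygens, one of which (2-OMe) is twisted out of plane.

Step 4
Reactants: 7 4-iodo-2,3,6-trimethoxyphenol
Product: 8 1-(benzyloxy)-4-iodo-2,3,6-trimethoxybenzene
Conditions: BnBr, K2CO3, DMF, rt to 50 °C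
Reagents that add atoms: benzyl bromide, BrCc1ccccc1
Why: Williamson ether synthesis, in which the hindered but acidic 2,6-dimethoxyphenol is alkylated by the reactive benzylic bromide and the sensitive iodophenol is thereby stabilised.

Step 5
Reactants: 8 1-(benzyloxy)-4-iodo-2,3,6-trimethoxybenzene; 9 trimethylsilylacetylene
Product: 10 {[4-(benzyloxy)-2,3,5-trimethoxyphenyl]ethynyl}trimethylsilane
Conditions: PdCl2(PPh3)2 (cat.), CuI (cat.), Et3N, THF, 50 °C
Reagents that add atoms: none
Why: Sonogashira coupling of an aryl iodide with a silyl-capped terminal alkyne, the silyl cap preventing double arylation and the iodide being reactive enough despite the electron-rich ring.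

Step 6
Reactants: 10 {[4-(benzyloxy)-2,3,5-trimethoxyphenyl]ethynyl}trimethylsilane
Product: 11 1-(benzyloxy)-4-ethynyl-2,3,6-trimethoxybenzene
Conditions: K2CO3 (cat.), MeOH–THF, rt
Reagents that add atoms: none
Why: Carbonate-catalysed methanolysis of the alkynyl C–Si bond (protodesilylation), which leaves the benzyl and methyl ethers untouched.

Step 7
Reactants: 2 3,5-bis(benzyloxy)-2-iodophenol; 11 1-(benzyloxy)-4-ethynyl-2,3,6-trimethoxybenzene; 12 carbon monoxide
Product: 15 5,7-bis(benzyloxy)-2-[4-(benzyloxy)-2,3,5-trimethoxyphenyl]-4H-chromen-4-one, via o-hydroxyaryl ynone 13 (not isolated), via diethylamino enaminone 14 (not isolated)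
Conditions: PdCl2(dppf) (5 mol %), CO (10 bar), Et2NH, 100 °C, autoclave, no copper
Reagents that add atoms: diethylamine, CCNCC (present in intermediate 14 only, released again on ring closure)
Why: Pd(0) inserts into the C–I bond of 2, CO insertion gives the aroyl-Pd(II) iodide, and amine-assisted transfer of the acetylide of 11 followed by reductive elimination forms C4a–C4 and C4–C3 in ynone 13. Diethylamine then adds to the β-carbon of the ynone to give enaminone 14, and the phenolic oxygen attacks that same carbon and expels the amine, forming O1–C2. The closest known reaction type is the Pd-catalysed carbonylative Sonogashira coupling–annulation of o-iodophenols with terminal arylalkynes to flavones in a secondary amine. The pyranone ring is closed by a 6-endo addition–elimination (6-endo-trig on the enaminone), and no stereocentre is created. The step needs 6-endo over 5-exo closure (aurone), which the amine relay secures because the β-carbon of 14 is the only electrophilic site left, and carbonylative over direct coupling (benzofuran), which CO pressure and the absence of copper secure. The free OH ortho to iodine in 2 supplies the ring oxygen, and the benzyl and methyl ethers are inert to the conditions.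

Step 8
Reactants: 15 5,7-bis(benzyloxy)-2-[4-(benzyloxy)-2,3,5-trimethoxyphenyl]-4H-chromen-4-one
Product: 16 5,7-dihydroxy-2-(4-hydroxy-2,3,5-trimethoxyphenyl)-4H-chromen-4-one (5,7,4'-trihydroxy-2',3',5'-trimethoxyflavone)
Conditions: H2 (1 atm), 10% Pd/C, THF–MeOH, rt
Reagents that add atoms: none
Why: Catalytic hydrogenolysis of the three benzylic C–O bonds, under which the aryl methyl ethers and the conjugated C2=C3 bond of the pyranone should not be reduced at 1 atm and room temperature if the reaction is stopped once the benzyl groups are gone.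

**Compound list**
1 | 3,5-bis(benzyloxy)phenol | Oc1cc(OCc2ccccc2)cc(OCc2ccccc2)c1 | starting material
2 | 3,5-bis(benzyloxy)-2-iodophenol | Oc1cc(OCc2ccccc2)cc(OCc2ccccc2)c1I | intermediate
3 | 1,2,4-trimethoxybenzene | COc1ccc(OC)c(OC)c1 | starting material
4 | (2,3,6-trimethoxyphenyl)lithium | [Li]c1c(OC)ccc(OC)c1OC | intermediate (not isolated)
5 | dimethyl (2,3,6-trimethoxyphenyl)boronate | COB(OC)c1c(OC)ccc(OC)c1OC | intermediate (not isolated)
6 | 2,3,6-trimethoxyphenol | COc1ccc(OC)c(OC)c1O | intermediate
7 | 4-iodo-2,3,6-trimethoxyphenol | COc1cc(I)c(OC)c(OC)c1O | intermediate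
8 | 1-(benzyloxy)-4-iodo-2,3,6-trimethoxybenzene | COc1cc(I)c(OC)c(OC)c1OCc1ccccc1 | intermediate
9 | trimethylsilylacetylene | C#C[Si](C)(C)C | starting material
10 | {[4-(benzyloxy)-2,3,5-trimethoxyphenyl]ethynyl}trimethylsilane | COc1cc(C#C[Si](C)(C)C)c(OC)c(OC)c1OCc1ccccc1 | intermediate
11 | 1-(benzyloxy)-4-ethynyl-2,3,6-trimethoxybenzene | C#Cc1cc(OC)c(OCc2ccccc2)c(OC)c1OC | intermediate
12 | carbon monoxide | [C-]#[O+] | starting material
13 | 1-[2,4-bis(benzyloxy)-6-hydroxyphenyl]-3-[4-(benzyloxy)-2,3,5-trimethoxyphenyl]prop-2-yn-1-one | O=C(C#Cc1cc(OC)c(OCc2ccccc2)c(OC)c1OC)c1c(O)cc(OCc2ccccc2)cc1OCc1ccccc1 | intermediate (not isolated)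
14 | (E)-1-[2,4-bis(benzyloxy)-6-hydroxyphenyl]-3-[4-(benzyloxy)-2,3,5-trimethoxyphenyl]-3-(diethylamino)prop-2-en-1-one (E drawn; the push–pull C=C isomerises readily and either isomer can close) | CCN(CC)/C(=C/C(=O)c1c(O)cc(OCc2ccccc2)cc1OCc1ccccc1)c1cc(OC)c(OCc2ccccc2)c(OC)c1OC | intermediate (not isolated)
15 | 5,7-bis(benzyloxy)-2-[4-(benzyloxy)-2,3,5-trimethoxyphenyl]-4H-chromen-4-one | COc1cc(-c2cc(=O)c3c(OCc4ccccc4)cc(OCc4ccccc4)cc3o2)c(OC)c(OC)c1OCc1ccccc1 | intermediate
16 | 5,7-dihydroxy-2-(4-hydroxy-2,3,5-trimethoxyphenyl)-4H-chromen-4-one | COc1cc(-c2cc(=O)c3c(O)cc(O)cc3o2)c(OC)c(OC)c1O | target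

**Step count**
Total steps: 8. Longest linear sequence: 7 steps (steps 2–8, from 1,2,4-trimethoxybenzene); the A-ring branch contributes step 1.

**Steps most likely to fail**

1. Step 7 (key step). Oxidative addition at the electron-rich iodide flanked by two oxygen substituents may be slow. The aroyl-palladium species may then be intercepted by diethylamine (amide or keto-amide formation), direct non-carbonylative coupling may lead on to a benzofuran, or 5-exo closure may give the aurone.
Fallback, setting out from 1 and 11 and returning at 13 and then 15: magnesium-mediated ortho-specific formylation of 1 (MgCl2, Et3N, paraformaldehyde, MeCN, reflux) should give 2,4-bis(benzyloxy)-6-hydroxybenzaldehyde F1. Alkyne 11 is deprotonated with n-BuLi (THF, −78 °C) to {[4-(benzyloxy)-2,3,5-trimethoxyphenyl]ethynyl}lithium F2. About 2.2 equivalents of F2 are added to F1; the first equivalent only deprotonates the phenol and returns 11 on aqueous NH4Cl work-up. This should give racemic 3,5-bis(benzyloxy)-2-{3-[4-(benzyloxy)-2,3,5-trimethoxyphenyl]-1-hydroxyprop-2-yn-1-yl}phenol F3. MnO2 (CH2Cl2, rt) oxidises the propargylic, benzylic alcohol to ynone 13, now isolated. Et2NH in EtOH then closes 13 through enaminone 14 to flavone 15, where the route is rejoined without any palladium–CO chemistry.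

2. Step 1. Iodination may take place para to the OH (between the two benzyloxy groups) or go on to the diiodide, and the isomers may be hard to separate.
Fallback, setting out from 1 and returning at 2: the regiochemistry is set by coordination instead of electrophilic substitution. MOMCl/iPr2NEt (CH2Cl2) gives 1,3-bis(benzyloxy)-5-(methoxymethoxy)benzene F4. n-BuLi (THF, 0 °C) should lithiate between the chelating OMOM group and the neighbouring benzyloxy group to give [2,4-bis(benzyloxy)-6-(methoxymethoxy)phenyl]lithium F5. An iodine quench gives 1,5-bis(benzyloxy)-2-iodo-3-(methoxymethoxy)benzene F6, and HCl in MeOH removes the MOM group to give 2.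

3. Step 3. The very electron-rich phenol may be oxidised by iodine (phenoxyl coupling, quinone formation), iodination may compete at C5 para to a methoxy group, and the iodophenol may degrade before benzylation.
Fallback, setting out from 6 and returning at 11: the alkyne carbon is introduced as a formyl group. Phenol-directed Duff formylation (hexamethylenetetramine, AcOH, reflux; then aq. HCl) should give 4-hydroxy-2,3,5-trimethoxybenzaldehyde F7. Benzylation (BnBr, K2CO3, DMF) gives 4-(benzyloxy)-2,3,5-trimethoxybenzaldehyde F8. Seyferth–Gilbert homologation with the Ohira–Bestmann reagent (dimethyl (1-diazo-2-oxopropyl)phosphonate, K2CO3, MeOH, rt) converts F8 directly into alkyne 11, bypassing 7, 8 and 10.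

**Further compounds**
F1 | step 7 | 2,4-bis(benzyloxy)-6-hydroxybenzaldehyde | O=Cc1c(O)cc(OCc2ccccc2)cc1OCc1ccccc1
F2 | step 7 | {[4-(benzyloxy)-2,3,5-trimethoxyphenyl]ethynyl}lithium | [Li]C#Cc1cc(OC)c(OCc2ccccc2)c(OC)c1OC
F3 | step 7 | 3,5-bis(benzyloxy)-2-{3-[4-(benzyloxy)-2,3,5-trimethoxyphenyl]-1-hydroxyprop-2-yn-1-yl}phenol (racemic) | OC(C#Cc1cc(OC)c(OCc2ccccc2)c(OC)c1OC)c1c(O)cc(OCc2ccccc2)cc1OCc1ccccc1
F4 | step 1 | 1,3-bis(benzyloxy)-5-(methoxymethoxy)benzene | COCOc1cc(OCc2ccccc2)cc(OCc2ccccc2)c1
F5 | step 1 | [2,4-bis(benzyloxy)-6-(methoxymethoxy)phenyl]lithium | [Li]c1c(OCOC)cc(OCc2ccccc2)cc1OCc1ccccc1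
F6 | step 1 | 1,5-bis(benzyloxy)-2-iodo-3-(methoxymethoxy)benzene | COCOc1cc(OCc2ccccc2)cc(OCc2ccccc2)c1I
F7 | step 3 | 4-hydroxy-2,3,5-trimethoxybenzaldehyde | COc1cc(C=O)c(OC)c(OC)c1O
F8 | step 3 | 4-(benzyloxy)-2,3,5-trimethoxybenzaldehyde | COc1cc(C=O)c(OC)c(OC)c1OCc1ccccc1
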